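All runs were computed on assumed constants, noise included.

The easy step came first: with 0.2 mol% of catalyst on substrate, each catalyst has to turn over 500 times to use up the substrate charged, so I counted turnovers.

| flask | substrate | reagent | free catalyst | remark | time |
|---|---|---|---|---|---|
| elm | 6.5 mM | 1.2 equiv | 0.2 mol% | run made earlier |  |
| birch | 120 mM | 1.2 equiv | 0.2 mol% | run made earlier |  |
| gamma | 80 mM | 1.20 equiv | 0.2 mol% |  | 3.0 min |
| alpha | 40 mM | 1.20 equiv | 0.2 mol% |  | 3.0 min |
| zeta | 20 mM | 1.20 equiv | 0.2 mol% |  | 3.0 min |
| delta | 5.0 mM | 1.20 equiv | 0.2 mol% |  | 3.0 min |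

| run | time / s | target / % | substrate / % |
|---|---|---|---|
| elm | 20.0 | 5.3 | 94.0 |
| elm | 40.0 | 10.2 | 89.5 |
| elm | 50.0 | 12.6 | 87.6 |
| elm | 80.0 | 19.7 | 80.9 |
| elm | 90.0 | 21.6 | 78.0 |
| birch | 10.0 | 8.2 | 91.5 |
| birch | 25.0 | 17.2 | 81.9 |
| birch | 40.0 | 24.2 | 73.3 |
| birch | 60.0 | 28.8 | 63.8 |
| birch | 90.0 | 33.2 | 52.0 |

(standard deviation of a reading: 0.3 percentage points)



- ranking by amount of target, in percent of the substrate charged, from high to low, at 3.0 min (gamma / alpha / zeta / delta)
- the same order at 20 s (gamma / alpha / zeta / delta)
- the amount of target, in percent of the substrate charged of the flask you put first, at 3.0 min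
- the amount of target, in percent of the substrate charged of the flask you put last, at 3.0 min

In elm, 10.2% target at 40.0 s is 51.0 turnovers, a turnover rate (turnover frequency) of 1.27 s⁻¹ per catalyst charged. In birch, 8.2% at 10.0 s gives 4.10 s⁻¹. Birch therefore ran faster, but by a factor of 3.23 for a charge 18.5 times larger. So I drew a rate that levels off, a ceiling times the charge over the charge plus a constant, and the two runs gave a constant of 17.4 mM and a ceiling of 4.70 s⁻¹.

Delta's starting turnover rate, turnovers per second per catalyst at its charge, came to 1.05 s⁻¹. Zeta's was 2.51 s⁻¹, alpha's 3.27 s⁻¹ and gamma's 3.86 s⁻¹. At 20 s these count 15.4% target in gamma, 13.1% in alpha, 10.0% in zeta and 4.20% in delta, and that was my early order. Held for 180 s, they count 37.7% of delta's charge and 90.3% of zeta's, so I put delta below zeta.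

The weak link was holding the starting rate while substrate falls. I reforged it by taking each rate at the charge halfway through that count: 4.06 mM in delta gives 31.9% consumed, and 11.0 mM in zeta gives 65.3%. In birch, target and substrate together fell short of the charge by 14.8% at 90.0 s. Scaling birch's gap by charge, time and the square of the target gave the figures I committed to: 30.8% target in delta and 52.8% in zeta. Gamma's charge is 4.00 times zeta's, so I expected it to lose its early lead; zeta against alpha I left open.

The forecast gave zeta > alpha > gamma > delta at 3.0 min and gamma > alpha > zeta > delta at 20 s, with 48% for the first flask and 35% for the last, and it noted: “Zeta/alpha and gamma/delta are close calls”. The flasks gave zeta > alpha > gamma > delta and gamma > alpha > zeta > delta, with 52.8% and 32.0%.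

    catalyst intermediate C → free catalyst + target (k = 9.64 s⁻¹)
    catalyst intermediate B ⇌ released group + catalyst intermediate C (K = 0.0190 M, k = 15.0 s⁻¹)
    reagent + free catalyst ⇌ catalyst intermediate A (K = 4100 L mol⁻¹, k = 3940 L mol⁻¹ s⁻¹)
    target + released group → side product (k = 0.233 L mol⁻¹ s⁻¹)
    substrate + catalyst intermediate A ⇌ catalyst intermediate B (K = 42.0 L mol⁻¹, k = 579 L mol⁻¹ s⁻¹)

Zeta had not come to rest at 3.00 min: 35.7% of its substrate remained, and by 30.0 min its target had fallen to 12.4%, with side product at 87.6%. At 3.00 min delta held more substrate than zeta, 67.1%. Its starting rate of 1.05 s⁻¹, held unchanged, counts 189 of its 500 turnovers by 180 s, and the 32.9% of substrate used is 164. For the neighbour flask, delta read at 50 s, the same rate counts 10.5% against 10.4% target. Ten times the time took delta from 32.0% target to 43.3%, with side product at 54.9%.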